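The earlier runs and the new flask are simulated for an exercise.

Electrophile plus product tracks the feed: in the elm run at 6.00 d they sum to 75.3% of the charge, and 75.0% had gone in. So my reckoning for the flask turned on how fast electrophile is cleared.

| flask | electrophile | free base | gas | remark | time |
|---|---|---|---|---|---|
| elm | 0.10 M (fed, over 8.0 d) | 0.15 M | 4.4 mM (held) | run made earlier; the fed solution adds 0.25 times the starting volume |  |
| larch | 0.10 M (fed, over 8.0 d) | 0.60 M | 4.4 mM (held) | run made earlier; the fed solution adds 0.25 times the starting volume |  |
| oak | 0.15 M (fed, over 8.0 d) | 0.30 M | 4.4 mM (held) | run made earlier; the fed solution adds 0.25 times the starting volume |  |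
| flask | 0.10 M (fed, over 8.0 d) | 0.300 M | 4.4 mM (held) | the fed solution adds 0.25 times the starting volume | 10 d |

| run | time / d | electrophile / % | product / % |
|---|---|---|---|
| elm | 0.500 | 5.3 | 0.4 |
| elm | 0.833 | 8.1 | 2.5 |
| elm | 1.04 | 9.7 | 3.8 |
| elm | 1.67 | 13.1 | 7.7 |
| elm | 2.50 | 16.5 | 14.2 |
| elm | 4.00 | 21.1 | 28.7 |
| elm | 6.00 | 24.0 | 51.3 |
| larch | 0.500 | 5.4 | 0.9 |
| larch | 0.833 | 8.2 | 2.7 |
| larch | 1.04 | 9.2 | 3.4 |
| larch | 1.67 | 13.3 | 7.3 |
| larch | 2.50 | 17.5 | 14.2 |
| larch | 4.00 | 20.9 | 28.8 |
| larch | 6.00 | 23.9 | 51.4 |
| oak | 0.500 | 5.1 | 0.5 |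
| oak | 0.833 | 8.0 | 2.5 |
| oak | 1.67 | 13.8 | 7.3 |
| oak | 3.00 | 19.6 | 17.0 |
| oak | 6.00 | 27.1 | 47.6 |

(readings scatter by 0.3 percentage points)

- amounts are per litre of the starting volume; all of the dose is in the solution fed
- the earlier runs were read with a standard deviation of 0.3 percentage points
- at the start none of the gas is in solution
- percentages count the whole charge, also what has not yet gone in
- the earlier runs do not show how much of nucleophile is bound; that part of a forecast is a guess

- part of the electrophile that has reacted at 10 d
- share of the unused nucleophile that is free and not bound as protonated nucleophile, at 10 d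

Does free base matter? Going from 0.15 M in elm to 0.60 M in larch left product at 51.3% against 51.4% at 6.00 d. So I carried elm over to the flask, which has elm's charge and feed and 0.300 M of free base.

How fast is the clearing? I took the clearing constant, product gained per day over mean electrophile present, a pseudo-first-order constant; between 4.00 d and 6.00 d elm reads 0.501 d⁻¹.

How high does electrophile stand when the feed stops? The feed brings 0.125 d⁻¹ of the charge, so feed and clearing balance at a hold level of 24.9%. The relaxation time 2.00 d is a quarter of the feed time, so I expected the flask to reach that level.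

What is left at 10 d? Decay over the last 2.00 d leaves 9.16%, so I committed to 90.8% reacted. Oak, charged with more electrophile and more free base than elm, read slower, at 0.437 d⁻¹ between 3.00 d and 6.00 d; larch had shown no gain from free base, and electrophile falls once the feed stops, so I took my figure as leaning low. The runs do not show how much nucleophile is bound, so I gave no figure for its free share.

The forecast gave 91.3%, above my 90.8%, and 85% free, with the words “nucleophile should be mostly free, but that is a guess”.

The flask gave 91.8% and 5.45%: electrophile stood at 24.9% at 8.00 d, against my 24.9%, and at 10 d protonated nucleophile was 0.0675 M beside 0.00389 M of nucleophile.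

    electrophile + nucleophile ⇌ acid set free + product (K = 13.0, k = 0.110 M⁻¹ min⁻¹)
    nucleophile + acid set free ⇌ protonated nucleophile, settled at all times (K = 2.10 × 10⁶ M⁻¹)
    acid set free + free base ⇌ salt of the base (K = 44000 M⁻¹, k = 0.380 M⁻¹ min⁻¹)
    gas ⇌ nucleophile, rate k4*(csat - [nucleophile]) (kL = 0.0100 min⁻¹)

The neighbour flask takes 0.25 M of electrophile. A straight line through elm and oak, reciprocal clearing constant against charge, gives it 0.348 d⁻¹, a hold level of 36.0%, and 17.9% left at 10 d. That neighbour flask showed 1.70% free nucleophile and kept 20.3% of its electrophile at 10.0 d.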